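**Plan**

Prostanoid numbering is used: C1 ester carbon, C4 acetoxy carbinol, C5=C6 (E), C8 and C12 the two sp3 carbons of the cyclopentenone ring, C9 ketone, C10=C11, C13–C20 the (Z)-octenyl chain.
Cuts: first the acetyl–O bond at C12, then C7–C8 (ring half C8–C20 plus chain half C1–C7), then C12–C13 in the ring half and C5=C6 in the chain half.
Enabling feature: C8 is the only enolisable carbon of the five-membered ring (C12 is quaternary, C10 is vinylic). C7 is the free primary end of the allyl unit C5–C7, whose other end is flanked by the C4 acetoxy group. An enolate/π-allyl pairing is therefore unambiguous on both sides, but it must be generated without base because the C12 oxygen sits β to the C9 ketone.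
Forward: the ring is bought as (R)-4-silyloxycyclopentenone. A (Z)-octenylbarium reagent adds to its carbonyl (C12–C13), C9 is deprotected and oxidised, and one silylation gives the C9 silyl dienol ether. The chain is joined at C7–C8, and C12 is acetylated last.
The L-glutamic-acid-derived (S)-lactone supplies C1–C5. Methylenation, lactone opening with acetylation, and cross metathesis with allyl methyl carbonate add C6–C7.
Stereochemistry: C4 comes from the chiral pool. C12 is set by relay from the C9 silyloxy centre, which is later erased. C8 is set by substrate control from C12 in the coupling. The Z alkene comes from semihydrogenation and the E alkene from metathesis.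

Key step: step 11

**Route**

Step 1
Reactants: 1 oct-2-yn-1-ol
Product: 2 (Z)-oct-2-en-1-ol
Conditions: H2 (1 atm), Pd on CaCO3 poisoned with Pb(OAc)2 (Lindlar catalyst), quinoline, hexane, rt
Reagents that add atoms: none
Why: Lindlar semihydrogenation delivers both hydrogens to the same face of the alkyne on the poisoned palladium surface, so the C14=C15 alkene should form as the Z isomer and the reduction should stop there.

Step 2
Reactants: 2 (Z)-oct-2-en-1-ol
Product: 3 (Z)-1-chlorooct-2-ene
Conditions: PPh3, CCl4, CH2Cl2, 0 °C to rt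
Reagents that add atoms: carbon tetrachloride ClC(Cl)(Cl)Cl
Why: The Appel reaction replaces the primary allylic hydroxyl through its oxyphosphonium salt by direct SN2 attack of chloride under neutral conditions, which should leave the position and the Z geometry of the alkene untouched.

Step 3
Reactants: 3 (Z)-1-chlorooct-2-ene; 4 (R)-4-(tert-butyldimethylsilyloxy)cyclopent-2-en-1-one
Product: 6 (1S,4R)-4-(tert-butyldimethylsilyloxy)-1-[(Z)-oct-2-enyl]cyclopent-2-en-1-ol (OH cis to OTBS), via (Z)-oct-2-enylbarium chloride 5 (not isolated)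
Conditions: BaI2, lithium biphenylide (Li, biphenyl), THF, rt; 3, −78 °C; then 4, −78 °C; aq. NH4Cl
Reagents that add atoms: none
Why: In the allylbarium carbonyl addition the reagent made at −78 °C from an allylic chloride and activated barium reacts at its unsubstituted α terminus with retention of the Z geometry and attacks enones in the 1,2 sense, and the C9 silyloxy group should steer it to the opposite ring face so that the new C12 hydroxyl stands cis to OTBS, the minor diastereomer being removable by chromatography.

Step 4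
Reactants: 6 (1S,4R)-4-(tert-butyldimethylsilyloxy)-1-[(Z)-oct-2-enyl]cyclopent-2-en-1-ol
Product: 7 (1S,4R)-1-[(Z)-oct-2-enyl]cyclopent-2-ene-1,4-diol (cis diol)
Conditions: Bu4NF·3H2O, THF, 0 °C to rt
Reagents that add atoms: none
Why: Fluoride-mediated desilylation, driven by the strong Si–F bond, frees the C9 alcohol under non-acidic conditions that should not ionise the tertiary allylic C12 alcohol.

Step 5
Reactants: 7 (1S,4R)-1-[(Z)-oct-2-enyl]cyclopent-2-ene-1,4-diol
Product: 8 (S)-4-hydroxy-4-[(Z)-oct-2-enyl]cyclopent-2-en-1-one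
Conditions: activated MnO2 (excess), CH2Cl2, rt
Reagents that add atoms: none
Why: The MnO2 allylic oxidation acts only on the secondary allylic C9 alcohol, the tertiary C12 alcohol being neither oxidisable nor transposed by this chromium-free oxidant, and the C9 centre that relayed its chirality to C12 is erased here.

Step 6
Reactants: 8 (S)-4-hydroxy-4-[(Z)-oct-2-enyl]cyclopent-2-en-1-one
Product: 9 (R)-5-[(Z)-oct-2-enyl]-2,5-bis(trimethylsilyloxy)cyclopenta-1,3-diene
Conditions: Me3SiOTf (2.5 equiv), Et3N (4 equiv), CH2Cl2, −20 to 0 °C; pentane extraction under argon, used at once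
Reagents that add atoms: trimethylsilyl trifluoromethanesulfonate C[Si](C)(C)OS(=O)(=O)C(F)(F)F
Why: Soft enolisation with silyl triflate and amine silylates the tertiary alcohol and the ketone oxygen in one operation, and because C12 is quaternary the only removable proton of the O-silylated enone is on C8, so a single cross-conjugated silyl dienol ether should form without any free enolate that could expel the C12 oxygen.

Step 7
Reactants: 10 (S)-5-(hydroxymethyl)dihydrofuran-2(3H)-one (the lactone derived from L-glutamic acid)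
Product: 11 (S)-5-oxotetrahydrofuran-2-carbaldehyde
Conditions: Dess–Martin periodinane, CH2Cl2, 0 °C to rt; filtration through silica
Reagents that add atoms: none
Why: The Dess–Martin oxidation stops at the aldehyde under nearly neutral, water-free conditions, which should protect the epimerisable C4 centre and avoid hydrate formation.

Step 8
Reactants: 11 (S)-5-oxotetrahydrofuran-2-carbaldehyde
Product: 12 (S)-5-vinyldihydrofuran-2(3H)-one
Conditions: MePPh3Br, KN(SiMe3)2, THF, 0 °C; then 11, −78 °C to rt
Reagents that add atoms: methyltriphenylphosphonium bromide C[P+](c1ccccc1)(c1ccccc1)c1ccccc1.[Br-]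
Why: Wittig methylenation at low temperature should be faster at the aldehyde than attack on the lactone or enolisation, so C4 keeps the configuration inherited from L-glutamic acid.

Step 9
Reactants: 12 (S)-5-vinyldihydrofuran-2(3H)-one
Product: 15 methyl (S)-4-acetoxyhex-5-enoate, via potassium (S)-4-hydroxyhex-5-enoate 13 (not isolated), via methyl (S)-4-hydroxyhex-5-enoate 14 (not isolated)
Conditions: KOH (1 equiv), MeOH/H2O, 0 °C to rt, evaporate; MeI, DMF, rt; then Ac2O, pyridine, DMAP (cat.), 0 °C to rt
Reagents that add atoms: potassium hydroxide [K+].[OH-]; iodomethane CI; acetic anhydride CC(=O)OC(C)=O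
Why: Saponification, SN2 O-methylation of the carboxylate and DMAP-catalysed acetylation are telescoped so that the γ-hydroxy ester is capped as its acetate before it can close back to the lactone, and no bond to C4 is broken.

Step 10
Reactants: 15 methyl (S)-4-acetoxyhex-5-enoate; 16 allyl methyl carbonate (3 equiv)
Product: 17 methyl (S,E)-4-acetoxy-7-(methoxycarbonyloxy)hept-5-enoate
Conditions: second-generation Hoveyda–Grubbs catalyst (3 mol %), CH2Cl2, 40 °C
Reagents that add atoms: none
Why: Olefin cross metathesis between the slowly homodimerising secondary allylic acetate and an excess of the fast-reacting allyl carbonate should favour the cross product, and the reversibility of the process favours the E C5=C6 alkene.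

Step 11
Reactants: 9 (R)-5-[(Z)-oct-2-enyl]-2,5-bis(trimethylsilyloxy)cyclopenta-1,3-diene; 17 methyl (S,E)-4-acetoxy-7-(methoxycarbonyloxy)hept-5-enoate (1.2 equiv)
Product: 18 methyl (4S,5E)-4-acetoxy-7-[(1R,2R)-2-[(Z)-oct-2-enyl]-5-oxo-2-(trimethylsilyloxy)cyclopent-3-en-1-yl]hept-5-enoate
Conditions: Pd2(dba)3·CHCl3 (2.5 mol %), 1,2-bis(diphenylphosphino)ethane (6 mol %), THF, 25 to 45 °C
Reagents that add atoms: none
Why: Zerovalent palladium ionises the primary allylic carbonate of 17 far faster than the secondary C4 acetate, carbon dioxide is lost, and the released methoxide attacks the enol silicon of 9, so the C9 enolate is formed next to the syn π-allylpalladium cation (C5–C7) without external base and attacks it at C7. The closest known reaction type is the neutral Tsuji–Trost allylation of ketone silyl enol ethers with allylic carbonates, and no ring is closed. The new C8 stereocentre is controlled by the quaternary C12 neighbour, since the electrophile should approach planar C8 anti to the larger and better σ-donating octenyl CH2 branch and hence cis to the C12 oxygen, which is also the more stable arrangement of this epimerisable centre. On the ring the selectivity is structural, because the cross-conjugated enolate is nucleophilic at C8 only and neither C12 nor C10 offers a β-hydrogen for enone-forming elimination from a palladium enolate, while on the chain attack at the unhindered terminus C7, remote from the electron-withdrawing C4 acetoxy group, keeps the E alkene and leaves C4 untouched. The short life of the enolate and the poor leaving ability of the C12 silyloxy group should suppress E1cB loss of the C12 oxygen, and the slight excess of 17 keeps the catalyst away from the allylic acetate of the product.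

Step 12
Reactants: 18 the 12-O-trimethylsilyl ketone
Product: 19 methyl (4S,5E)-4-acetoxy-7-[(1R,2R)-2-hydroxy-2-[(Z)-oct-2-enyl]-5-oxocyclopent-3-en-1-yl]hept-5-enoate
Conditions: AcOH/THF/H2O (3:1:1), rt
Reagents that add atoms: none
Why: Mild acid hydrolysis of the labile trimethylsilyl ether should leave the acetate, the methyl ester, both alkenes and C8 untouched, since no base is present that could trigger retro-aldol opening of the β-hydroxy ketone.

Step 13
Reactants: 19 the C12 tertiary alcohol
Product: 20 methyl (4S,5E)-4-acetoxy-7-[(1R,2R)-2-acetoxy-2-[(Z)-oct-2-enyl]-5-oxocyclopent-3-en-1-yl]hept-5-enoate (target)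
Conditions: Ac2O (5 equiv), Sc(OTf)3 (3 mol %), MeCN, −20 °C
Reagents that add atoms: acetic anhydride CC(=O)OC(C)=O
Why: Lewis-acid-catalysed acylation with Sc(OTf)3 and acetic anhydride acetylates hindered tertiary alcohols at low temperature without amine base, which should avoid C8 epimerisation and E1cB loss of the new acetate, while ionisation at C12 is disfavoured because the cation would sit γ to the enone carbonyl.

**Compound list**

1 | oct-2-yn-1-ol | CCCCCC#CCO | starting material
2 | (Z)-oct-2-en-1-ol | CCCCC/C=C\CO | intermediate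
3 | (Z)-1-chlorooct-2-ene | CCCCC/C=C\CCl | intermediate
4 | (R)-4-(tert-butyldimethylsilyloxy)cyclopent-2-en-1-one | O=C1C=C[C@H](O[Si](C)(C)C(C)(C)C)C1 | starting material
5 | (Z)-oct-2-enylbarium chloride | CCCCC/C=C\C[Ba]Cl | intermediate
6 | (1S,4R)-4-(tert-butyldimethylsilyloxy)-1-[(Z)-oct-2-enyl]cyclopent-2-en-1-ol | CCCCC/C=C\C[C@@]1(O)C=C[C@H](O[Si](C)(C)C(C)(C)C)C1 | intermediate
7 | (1S,4R)-1-[(Z)-oct-2-enyl]cyclopent-2-ene-1,4-diol | CCCCC/C=C\C[C@@]1(O)C=C[C@H](O)C1 | intermediate
8 | (S)-4-hydroxy-4-[(Z)-oct-2-enyl]cyclopent-2-en-1-one | CCCCC/C=C\C[C@@]1(O)C=CC(=O)C1 | intermediate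
9 | (R)-5-[(Z)-oct-2-enyl]-2,5-bis(trimethylsilyloxy)cyclopenta-1,3-diene | CCCCC/C=C\C[C@@]1(O[Si](C)(C)C)C=CC(O[Si](C)(C)C)=C1 | intermediate
10 | (S)-5-(hydroxymethyl)dihydrofuran-2(3H)-one | OC[C@@H]1CCC(=O)O1 | starting material
11 | (S)-5-oxotetrahydrofuran-2-carbaldehyde | O=C[C@@H]1CCC(=O)O1 | intermediate
12 | (S)-5-vinyldihydrofuran-2(3H)-one | C=C[C@@H]1CCC(=O)O1 | intermediate
13 | potassium (S)-4-hydroxyhex-5-enoate | C=C[C@H](CCC(=O)[O-])O.[K+] | intermediate
14 | methyl (S)-4-hydroxyhex-5-enoate | C=C[C@H](CCC(=O)OC)O | intermediate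
15 | methyl (S)-4-acetoxyhex-5-enoate | C=C[C@H](CCC(=O)OC)OC(C)=O | intermediate
16 | allyl methyl carbonate | C=CCOC(=O)OC | starting material
17 | methyl (S,E)-4-acetoxy-7-(methoxycarbonyloxy)hept-5-enoate | COC(=O)OC/C=C/[C@H](CCC(=O)OC)OC(C)=O | intermediate
18 | methyl (4S,5E)-4-acetoxy-7-[(1R,2R)-2-[(Z)-oct-2-enyl]-5-oxo-2-(trimethylsilyloxy)cyclopent-3-en-1-yl]hept-5-enoate | CCCCC/C=C\C[C@@]1(O[Si](C)(C)C)C=CC(=O)[C@@H]1C/C=C/[C@H](CCC(=O)OC)OC(C)=O | intermediate
19 | methyl (4S,5E)-4-acetoxy-7-[(1R,2R)-2-hydroxy-2-[(Z)-oct-2-enyl]-5-oxocyclopent-3-en-1-yl]hept-5-enoate | CCCCC/C=C\C[C@@]1(O)C=CC(=O)[C@@H]1C/C=C/[C@H](CCC(=O)OC)OC(C)=O | intermediate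
20 | methyl (4S,5E)-4-acetoxy-7-[(1R,2R)-2-acetoxy-2-[(Z)-oct-2-enyl]-5-oxocyclopent-3-en-1-yl]hept-5-enoate | CCCCC/C=C\C[C@@]1(OC(C)=O)C=CC(=O)[C@@H]1C/C=C/[C@H](CCC(=O)OC)OC(C)=O | target

**Step count**

Total step count: 13.
Longest linear sequence: 9 (steps 1–6, then 11–13). The chain branch (steps 7–10) joins at step 11.

**Steps most likely to fail**

**Step 11.**
- What may go wrong: late ionisation of the C4 allylic acetate by zerovalent palladium, hydrolysis or Diels–Alder dimerisation of the silyl dienol ether before it couples, or insufficient facial selectivity at C8.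
- Fallback: classical SN2 alkylation of a preformed lithium enolate. It sets out from 8 and 15 and comes back at 19.
- Compound 8 is silylated with Et3SiOTf and 2,6-lutidine to (S)-4-(triethylsilyloxy)-4-[(Z)-oct-2-enyl]cyclopent-2-en-1-one F1.
- Compound 15 undergoes cross metathesis with allyl bromide (second-generation Hoveyda–Grubbs catalyst) to methyl (S,E)-4-acetoxy-7-bromohept-5-enoate F2.
- The enolate of F1 (LiN(iPr)2, THF/DMPU, −78 °C) is alkylated with F2 to the 12-O-triethylsilyl ketone F3.
- HF·pyridine in MeCN then converts F3 into 19.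

**Step 13.**
- What may go wrong: sluggish acylation of the hindered tertiary alcohol, so that dehydration, enol acetate formation at C9 or loss of the new acetate by elimination takes over.
- Fallback: the acetate is installed before the ketone exists. It sets out from 6 and comes back at 20.
- Compound 6 is acetylated (Ac2O, DMAP, Et3N) to (1S,4R)-4-(tert-butyldimethylsilyloxy)-1-[(Z)-oct-2-enyl]cyclopent-2-en-1-yl acetate F4.
- HF·pyridine converts F4 into (1S,4R)-4-hydroxy-1-[(Z)-oct-2-enyl]cyclopent-2-en-1-yl acetate F5.
- MnO2 oxidises F5 to (S)-1-[(Z)-oct-2-enyl]-4-oxocyclopent-2-en-1-yl acetate F6.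
- Me3SiOTf/Et3N converts F6 into (R)-1-[(Z)-oct-2-enyl]-3-(trimethylsilyloxy)cyclopenta-2,4-dien-1-yl acetate F7.
- F7 is coupled with 17 under the conditions of step 11 and gives 20 directly.

**Step 3.**
- What may go wrong: erosion of the α-regioselectivity or the Z geometry if the barium reagent warms, enolisation of 4 with loss of silanol, or weak facial bias.
- Fallback: the octenyl chain is built stepwise by ester enolate addition and Z-selective Wittig olefination. It sets out from 4 and comes back at 7.
- The lithium enolate of ethyl acetate (LiN(iPr)2, THF, −78 °C) adds 1,2 to 4 and gives ethyl 2-[(1R,4R)-4-(tert-butyldimethylsilyloxy)-1-hydroxycyclopent-2-en-1-yl]acetate F8.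
- Et3SiOTf and 2,6-lutidine give its triethylsilyl ether F9.
- iBu2AlH at −78 °C gives 2-[(1R,4R)-4-(tert-butyldimethylsilyloxy)-1-(triethylsilyloxy)cyclopent-2-en-1-yl]acetaldehyde F10.
- Hexyltriphenylphosphonium bromide and NaN(SiMe3)2 give the bis-silyl ether of the (Z)-octenyl diol F11.
- Excess Bu4NF converts F11 into 7.

**Further compounds**

F1 | step 11 | (S)-4-(triethylsilyloxy)-4-[(Z)-oct-2-enyl]cyclopent-2-en-1-one | CCCCC/C=C\C[C@@]1(O[Si](CC)(CC)CC)C=CC(=O)C1
F2 | step 11 | methyl (S,E)-4-acetoxy-7-bromohept-5-enoate | BrC/C=C/[C@H](CCC(=O)OC)OC(C)=O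
F3 | step 11 | methyl (4S,5E)-4-acetoxy-7-[(1R,2R)-2-[(Z)-oct-2-enyl]-5-oxo-2-(triethylsilyloxy)cyclopent-3-en-1-yl]hept-5-enoate | CCCCC/C=C\C[C@@]1(O[Si](CC)(CC)CC)C=CC(=O)[C@@H]1C/C=C/[C@H](CCC(=O)OC)OC(C)=O
F4 | step 13 | (1S,4R)-4-(tert-butyldimethylsilyloxy)-1-[(Z)-oct-2-enyl]cyclopent-2-en-1-yl acetate | CCCCC/C=C\C[C@@]1(OC(C)=O)C=C[C@H](O[Si](C)(C)C(C)(C)C)C1
F5 | step 13 | (1S,4R)-4-hydroxy-1-[(Z)-oct-2-enyl]cyclopent-2-en-1-yl acetate | CCCCC/C=C\C[C@@]1(OC(C)=O)C=C[C@H](O)C1
F6 | step 13 | (S)-1-[(Z)-oct-2-enyl]-4-oxocyclopent-2-en-1-yl acetate | CCCCC/C=C\C[C@@]1(OC(C)=O)C=CC(=O)C1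
F7 | step 13 | (R)-1-[(Z)-oct-2-enyl]-3-(trimethylsilyloxy)cyclopenta-2,4-dien-1-yl acetate | CCCCC/C=C\C[C@@]1(OC(C)=O)C=CC(O[Si](C)(C)C)=C1
F8 | step 3 | ethyl 2-[(1R,4R)-4-(tert-butyldimethylsilyloxy)-1-hydroxycyclopent-2-en-1-yl]acetate | CCOC(=O)C[C@@]1(O)C=C[C@H](O[Si](C)(C)C(C)(C)C)C1
F9 | step 3 | ethyl 2-[(1R,4R)-4-(tert-butyldimethylsilyloxy)-1-(triethylsilyloxy)cyclopent-2-en-1-yl]acetate | CCOC(=O)C[C@@]1(O[Si](CC)(CC)CC)C=C[C@H](O[Si](C)(C)C(C)(C)C)C1
F10 | step 3 | 2-[(1R,4R)-4-(tert-butyldimethylsilyloxy)-1-(triethylsilyloxy)cyclopent-2-en-1-yl]acetaldehyde | O=CC[C@@]1(O[Si](CC)(CC)CC)C=C[C@H](O[Si](C)(C)C(C)(C)C)C1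
F11 | step 3 | (1S,4R)-4-(tert-butyldimethylsilyloxy)-1-[(Z)-oct-2-enyl]-1-(triethylsilyloxy)cyclopent-2-ene | CCCCC/C=C\C[C@@]1(O[Si](CC)(CC)CC)C=C[C@H](O[Si](C)(C)C(C)(C)C)C1
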